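**One-step world.** In a one-step world L and D give Z, one D per L. L, charged below D, is then the limiting reagent, and c_D falls by what L turns over.

| setting | north-west | north | east | flask |
|---|---|---|---|---|
| L | 0.050 M | 0.050 M | 0.050 M | 0.050 M |
| D | 0.15 M | 0.15 M | 0.30 M | 0.150 M |
| Q | 0.017 M | 0.038 M | 0.025 M | 0.0250 M |
| remark | run made earlier | run made earlier | run made earlier |  |
| time |  |  |  | 15 min |

| run | time / min | Z / % | L / % |
|---|---|---|---|
| north-west | 0.667 | 1.2 | 99.0 |
| north-west | 2.00 | 1.5 | 97.7 |
| north-west | 3.00 | 3.1 | 97.1 |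
| north-west | 5.00 | 5.6 | 95.2 |
| north-west | 8.00 | 9.1 | 90.4 |
| north-west | 10.0 | 13.7 | 85.8 |
| north-west | 12.0 | 18.2 | 80.7 |
| north | 1.50 | 2.1 | 99.5 |
| north | 3.00 | 2.5 | 97.1 |
| north | 5.00 | 4.2 | 95.5 |
| north | 6.00 | 5.3 | 94.5 |
| north | 8.00 | 8.2 | 92.0 |
| north | 10.0 | 11.4 | 89.0 |
| north | 12.0 | 15.4 | 84.8 |
| east | 1.00 | 1.9 | 97.3 |
| east | 2.00 | 5.9 | 95.5 |
| east | 3.00 | 8.2 | 91.8 |
| east | 6.00 | 24.0 | 76.3 |
| east | 12.0 | 72.8 | 27.7 |

(standard deviation of a reading: 0.5 percentage points)

- the Z in the flask at 15 min, as a percentage of the L charged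
- the L in the flask at 15 min, as a percentage of the L charged
- concentration of D at 15 min, in M



**Upper bound.** The flask's Q, 0.0250 M, lies between 0.017 M and 0.038 M. So I took the north-west run, which was ahead at its last reading. I let its Z grow on at the rate read from 8.00 min to 12.0 min, 0.173 /min, with no slowing as L ran down. That gave 30.6%.

**Lower bound.** I ran the north run on along its last straight slope, which gave 21.4%.

**Counting turnovers.** In the one-step world, one full turnover of L leaves the turnover floor, c_D charged less c_L charged: 0.100 M. My bounds on Z are part of a turnover, so they tightened c_D to between 0.135 M and 0.139 M.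

**The forecast.** It gave Z 25%, L 75% and c_D 0.1375 M, saying “D was never measured, so I assume 1:1 stoichiometry”. Its Z and c_D stood inside my brackets.

**The flask.** It gave Z 26.0%, L 74.0% and c_D 0.0602 M. Z fell inside the bracket, but c_D fell below the floor, with 74.0% of L still unturned.

    L + D + Z → 2 Z (k = 50.6 /M²/min)
    L + D → Z (k = 0.0557 /M/min)
    D ⇌ E (K = 0.847, k = 0.332 /min)
    D + Q → J (k = 2.69 /M/min)

**Where D went.** At 15.0 min the flask also held E 0.0530 M and J 0.0237 M, and neither is Z. The loss of D to E, both ways, and the length of the run acted together, as part of what kept Z at 26.0% in this flask: the same run without that loss gave 66.6%, and the flask left until 150 min gave >99.9%.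

**Second flask.** With L at 0.12 M the floor moves to 0.0300 M. That neighbour flask gave c_D 0.0250 M, again below its floor, with Z 62.7% and L 37.3%.

All runs were generated by integration on assumed constants; scatter was added.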